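Eudesmane numbering is used. The skeleton C1–C15 of the target, with one-carbon branches on C4, C10 and C11, is an intact head-to-tail farnesyl chain; this is the feature the key step exploits. Cutting C6–C7 and C5–C10 opens rings A and B to acyclic, achiral (2E,6E)-farnesyl diphosphate. One synthase-mediated cation–olefin cascade re-forms both bonds, closes the trans-decalin, sets C5, C7 and C10, and leaves two alkenes (C3=C4, C11=C12) in α-selinene. These handles then take all the oxygen: C12 becomes the methyl ester, C3=C4 delivers the 3α-angelate and a C4=C5 alkene, and a singlet-oxygen ene reaction places 5α-OOH and the C4=C15 methylene.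

Key step: step 3

Remark: open-chain compounds carry the same numbering (C6 = carbinol carbon of farnesol); 4 is drawn as the free acid but is made and used as its ammonium salt from isomerically pure (2E,6E)-farnesol; a recombinant synthase whose main product is α-selinene is assumed to be available by selection or engineering.

Step 1
Reactants: 1 (2E,6E)-farnesol
Product: 3 (2E,6E)-farnesyl chloride, via farnesyloxydimethylsulfonium chloride 2 (not isolated)
Conditions: NCS, Me2S, CH2Cl2, −30 °C to 0 °C
Reagents that add atoms: N-chlorosuccinimide, O=C1CCC(=O)N1Cl; dimethyl sulfide, CSC (its atoms stay only in 2)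
Why: Corey–Kim-type chlorination, in which the primary allylic hydroxyl becomes an alkoxysulfonium leaving group that chloride displaces in an SN2 step under neutral conditions, so neither allylic transposition nor E/Z drift of the C4=C5 alkene is expected.

Step 2
Reactants: 3 (2E,6E)-farnesyl chloride
Product: 4 (2E,6E)-farnesyl diphosphate
Conditions: (Bu4N)3HP2O7, MeCN, rt; cation-exchange resin (NH4+ form), aq. NH4HCO3; freeze-drying
Reagents that add atoms: tris(tetrabutylammonium) hydrogen diphosphate, CCCC[N+](CCCC)(CCCC)CCCC.CCCC[N+](CCCC)(CCCC)CCCC.CCCC[N+](CCCC)(CCCC)CCCC.OP(=O)([O-])OP(=O)([O-])[O-]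
Why: SN2 alkylation of the lipophilic diphosphate salt by a primary allylic chloride in a dipolar aprotic solvent, the standard preparation of allylic diphosphates, keeps both E alkenes intact, and the exchange to ammonium ions removes the tetrabutylammonium ions that would disturb the enzyme.

Step 3
Reactants: 4 (2E,6E)-farnesyl diphosphate
Product: 6 α-selinene (eudesma-3,11-diene; 5α-H 7β-isopropenyl 10β-methyl), via (R)-germacrene A 5 (not isolated)
Conditions: recombinant α-selinene-selective class 1 sesquiterpene synthase, MgCl2, HEPES buffer pH 7.5, DTT, pentane overlay, 30 °C; chromatography on AgNO3-impregnated SiO2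
Reagents that add atoms: none
Why: Magnesium ions held by the aspartate-rich motifs of the enzyme strip the diphosphate from C6, the resulting allyl cation is captured by C7 of the remote C7=C11 alkene (ten-membered ring, exo mode, charge on C11), and loss of a C12 proton parks the chain as the enzyme-bound triene 5. An active-site acid then protonates C1 of 5, the C10 cation is attacked across the ring by C5 of the C4=C5 alkene, which is a 6-endo closure for ring A and a 6-exo closure for ring B, and the C4 cation is quenched by removal of a C3 proton. The closest known reaction type is this very one, the 1,10-cyclisation and transannular closure run by class 1 sesquiterpene synthases of the selinene family, with the acid-induced cyclisation of germacrenes as its non-enzymatic relative. C7 is set by the alkene face that the folded chain offers to C6, whereas C5 and C10 are set together in the second closure, where anti addition across two E alkenes held in a crossed chair-like conformer with the C7 substituent equatorial can only give the trans fusion (5α-H, 10β-methyl); the absolute sense comes from the chiral pocket, since 4 is achiral. The step needs 1,10 closure rather than 1,6 or 1,11 closure (farnesyl counting), one absolute fold, and proton loss from C3 rather than C15: the E-configured C4=C5 alkene of the substrate blocks the six-membered alternative and both E alkenes secure the trans fusion, while the fold and the final deprotonation site rest on the choice of enzyme.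

Step 4
Reactants: 6 α-selinene
Product: 9 α-costol (eudesma-3,11(13)-dien-12-ol), via C12 allyllithium 7 (not isolated), via lithium allyltrimethoxyborate 8 (not isolated)
Conditions: n-BuLi, TMEDA, hexane, rt; B(OMe)3, THF, −78 °C to rt; H2O2, aq. NaOH, 0 °C
Reagents that add atoms: hydrogen peroxide, OO (oxygen of 9); n-butyllithium, [Li]CCCC (lithium of 7 and 8); trimethyl borate, COB(OC)OC (stays only in 8)
Why: Allylic lithiation of an isopropenyl group, borate trapping and oxidative C–B cleavage, known for limonene-type dienes: the methyl group of the 1,1-disubstituted alkene is kinetically the most acidic site, the 2-substituted allyl anion has two equivalent termini so no regioisomer can arise, and the ring alkene and the three stereocentres are spectators.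

Step 5
Reactants: 9 α-costol
Product: 10 α-costal (eudesma-3,11(13)-dien-12-al)
Conditions: MnO2, CH2Cl2, rt
Reagents that add atoms: none
Why: Selective MnO2 oxidation of a primary allylic alcohol to the enal is neutral and leaves the isolated C3=C4 alkene alone.

Step 6
Reactants: 10 α-costal
Product: 11 α-costic acid (eudesma-3,11(13)-dien-12-oic acid)
Conditions: NaClO2, NaH2PO4, 2-methyl-2-butene, t-BuOH/H2O, 0 °C to rt
Reagents that add atoms: sodium chlorite, [Na+].[O-]Cl=O
Why: Pinnick oxidation converts the enal into the acrylic acid under mildly acidic buffering, and the large excess of 2-methyl-2-butene traps the electrophilic chlorine by-product before it can reach C3=C4.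

Step 7
Reactants: 11 α-costic acid
Product: 12 methyl α-costate (methyl eudesma-3,11(13)-dien-12-oate)
Conditions: MeI, K2CO3, DMF, rt
Reagents that add atoms: iodomethane, CI
Why: SN2 O-alkylation of the carboxylate with iodomethane is a mild esterification that touches neither the acrylate nor the ring alkene.

Step 8
Reactants: 12 methyl α-costate
Product: 13 methyl 3α,4α-epoxyeudesm-11(13)-en-12-oate
Conditions: mCPBA, NaHCO3, CH2Cl2, 0 °C
Reagents that add atoms: 3-chloroperbenzoic acid, OOC(=O)c1cccc(Cl)c1
Why: Prilezhaev epoxidation takes the electron-rich trisubstituted C3=C4 alkene and ignores the electron-poor acrylate, and the peracid comes from the α face because the axial 10β-methyl group (C14) covers the β face, which sets the α C3–O bond and C4.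

Step 9
Reactants: 13 methyl 3α,4α-epoxyeudesm-11(13)-en-12-oate
Product: 14 methyl 3α,4β-dihydroxyeudesm-11(13)-en-12-oate
Conditions: HClO4 (cat.), THF/H2O, 0 °C to rt
Reagents that add atoms: water, O
Why: Acid-catalysed epoxide hydrolysis under the Fürst–Plattner rule: water attacks the protonated epoxide at the tertiary C4 from the β face, the mode matched both electronically and conformationally (trans-diaxial), so C4 is inverted to the axial 4β-carbinol while the C3–O bond and the 3α configuration stay untouched.

Step 10
Reactants: 14 methyl 3α,4β-dihydroxyeudesm-11(13)-en-12-oate; 15 angelic acid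
Product: 17 methyl 3α-angeloyloxy-4β-hydroxyeudesm-11(13)-en-12-oate, via angelic 2,4,6-trichlorobenzoic anhydride 16 (not isolated)
Conditions: 15, 2,4,6-trichlorobenzoyl chloride, Et3N, toluene, rt; then 14, 80 °C
Reagents that add atoms: 2,4,6-trichlorobenzoyl chloride, O=C(Cl)c1c(Cl)cc(Cl)cc1Cl (its acyl group stays only in 16)
Why: Yamaguchi-type mixed-anhydride esterification run without a nucleophilic pyridine catalyst: the secondary 3α-OH attacks the unhindered angeloyl carbonyl of 16 while the tertiary 4β-OH stays free, the absence of a conjugate-adding catalyst keeps the Z alkene from drifting to the tiglate, and the trans-diaxial arrangement excludes acyl migration.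

Step 11
Reactants: 17 methyl 3α-angeloyloxy-4β-hydroxyeudesm-11(13)-en-12-oate
Product: 19 methyl 3α-angeloyloxyeudesma-4,11(13)-dien-12-oate, via 4β-chlorosulfite 18 (not isolated)
Conditions: SOCl2, pyridine, 0 °C
Reagents that add atoms: thionyl chloride, O=S(Cl)Cl (its atoms stay only in 18)
Why: Chlorosulfite formation and pyridine-induced E2 elimination, the classical dehydration of an axial tertiary carbinol: the axial 4β leaving group has a single antiperiplanar ring hydrogen, the axial 5α-H placed there by the key step (H3 is equatorial), so the more substituted C4=C5 alkene should prevail over the exocyclic one, as it does with the trans-diaxial hydroxy esters derived from steroid 5α,6β-diols.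

Step 12
Reactants: 19 methyl 3α-angeloyloxyeudesma-4,11(13)-dien-12-oate
Product: 20 methyl 3α-angeloyloxy-5α-hydroperoxyeudesma-4(15),11(13)-dien-12-oate (target)
Conditions: O2, tetraphenylporphyrin (cat.), visible light, CH2Cl2, −20 °C; no reductive work-up
Reagents that add atoms: dioxygen, O=O
Why: Schenck ene reaction: singlet oxygen selects the only electron-rich alkene (tetrasubstituted C4=C5; acrylate and angelate are electron-poor), adds on the α face opposite the axial C14 methyl group, and on that face can reach only a C15 hydrogen, because C3 carries its hydrogen on the β face and 6α-H lies near the alkene plane, so the new C5–O bond is α and the alkene moves to C4=C15.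

Compound list
1 | (2E,6E)-farnesol | CC(C)=CCC/C(C)=C/CC/C(C)=C/CO | starting material
2 | farnesyloxydimethylsulfonium chloride | CC(C)=CCC/C(C)=C/CC/C(C)=C/CO[S+](C)C.[Cl-] | intermediate
3 | (2E,6E)-farnesyl chloride | CC(C)=CCC/C(C)=C/CC/C(C)=C/CCl | intermediate
4 | (2E,6E)-farnesyl diphosphate (handled as ammonium salt) | CC(C)=CCC/C(C)=C/CC/C(C)=C/COP(=O)(O)OP(=O)(O)O | intermediate
5 | (R)-germacrene A (1(10)E,4E-germacra-1(10),4,11-triene, 7β-isopropenyl) | CC(=C)[C@@H]1CC/C(C)=C/CC/C(C)=C/C1 | intermediate
6 | α-selinene (eudesma-3,11-diene; 5α-H, 7β-isopropenyl, 10β-methyl) | CC(=C)[C@@H]1CC[C@@]2(C)CCC=C(C)[C@@H]2C1 | intermediate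
7 | C12 allyllithium of α-selinene | [Li]CC(=C)[C@@H]1CC[C@@]2(C)CCC=C(C)[C@@H]2C1 | intermediate
8 | lithium allyltrimethoxyborate of α-selinene | [Li+].CO[B-](OC)(OC)CC(=C)[C@@H]1CC[C@@]2(C)CCC=C(C)[C@@H]2C1 | intermediate
9 | α-costol (eudesma-3,11(13)-dien-12-ol) | OCC(=C)[C@@H]1CC[C@@]2(C)CCC=C(C)[C@@H]2C1 | intermediate
10 | α-costal (eudesma-3,11(13)-dien-12-al) | O=CC(=C)[C@@H]1CC[C@@]2(C)CCC=C(C)[C@@H]2C1 | intermediate
11 | α-costic acid (eudesma-3,11(13)-dien-12-oic acid) | OC(=O)C(=C)[C@@H]1CC[C@@]2(C)CCC=C(C)[C@@H]2C1 | intermediate
12 | methyl α-costate | C=C(C(=O)OC)[C@@H]1CC[C@@]2(C)CCC=C(C)[C@@H]2C1 | intermediate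
13 | methyl 3α,4α-epoxyeudesm-11(13)-en-12-oate (5α-H) | C=C(C(=O)OC)[C@@H]1CC[C@@]2(C)CC[C@H]3O[C@@]3(C)[C@@H]2C1 | intermediate
14 | methyl 3α,4β-dihydroxyeudesm-11(13)-en-12-oate (4α-methyl, 5α-H) | C=C(C(=O)OC)[C@@H]1CC[C@@]2(C)CC[C@@H](O)[C@](C)(O)[C@@H]2C1 | intermediate
15 | angelic acid ((Z)-2-methylbut-2-enoic acid) | C/C=C(/C)C(=O)O | starting material
16 | angelic 2,4,6-trichlorobenzoic anhydride | C/C=C(/C)C(=O)OC(=O)c1c(Cl)cc(Cl)cc1Cl | intermediate
17 | methyl 3α-angeloyloxy-4β-hydroxyeudesm-11(13)-en-12-oate | C=C(C(=O)OC)[C@@H]1CC[C@@]2(C)CC[C@@H](OC(=O)/C(C)=C\C)[C@](C)(O)[C@@H]2C1 | intermediate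
18 | 4β-chlorosulfite of 17 | C=C(C(=O)OC)[C@@H]1CC[C@@]2(C)CC[C@@H](OC(=O)/C(C)=C\C)[C@](C)(OS(=O)Cl)[C@@H]2C1 | intermediate
19 | methyl 3α-angeloyloxyeudesma-4,11(13)-dien-12-oate | C=C(C(=O)OC)[C@@H]1CC[C@@]2(C)CC[C@@H](OC(=O)/C(C)=C\C)C(C)=C2C1 | intermediate
20 | methyl 3α-angeloyloxy-5α-hydroperoxyeudesma-4(15),11(13)-dien-12-oate | C=C(C(=O)OC)[C@@H]1CC[C@@]2(C)CC[C@@H](OC(=O)/C(C)=C\C)C(=C)[C@]2(OO)C1 | target

Total step count: 12. Longest linear sequence: 12 steps (1 to 20); 15 enters in step 10 without steps of its own.

Steps most likely to fail

Step 3. The risk is loss of product fidelity: terminal deprotonation at C15 instead of C3, or early release of the ten-membered triene. The fallback splits the cascade into an enzymatic and a chemical half.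
- It sets out from 4. A high-fidelity germacrene A synthase with MgCl2 is used only for the C6–C7 macrocyclisation, and (R)-germacrene A 5 is extracted cold into pentane and isolated.
- 5 is then closed across the ring with a mild Brønsted acid (silica gel or a trace of TsOH in pentane/CH2Cl2, 0 °C). This is a known transannular cyclisation in which the C7 substituent and the two E alkenes dictate the trans-decalin.
- α-Selinene is separated from its double-bond isomers on AgNO3-impregnated silica, and the route is rejoined at 6. This detour makes no compound outside the list (F0).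

Step 11. The risk is wrong regiochemistry of the elimination (proton loss from the C15 methyl group instead of C5) or interference by the neighbouring ester. The fallback fixes the alkene position by conjugation and sets C3 afterwards.
- It sets out from 14. Dess–Martin periodinane oxidises the secondary alcohol to methyl 4β-hydroxy-3-oxoeudesm-11(13)-en-12-oate F1.
- SOCl2/pyridine, followed by a trace of TsOH, dehydrates F1 and equilibrates the alkene into the conjugated, thermodynamically preferred ring position, giving methyl 3-oxoeudesma-4,11(13)-dien-12-oate F2.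
- Luche reduction (NaBH4, CeCl3·7H2O, MeOH, −20 °C) delivers hydride axially on the α face to give methyl 3β-hydroxyeudesma-4,11(13)-dien-12-oate F3.
- Mitsunobu esterification with angelic acid 15 (PPh3, DIAD, toluene, 0 °C) inverts C3, and the route is rejoined at 19.

Step 12. The risk is poor facial selectivity, because the axial 3α-ester screens part of the α face that the C14 methyl group otherwise leaves open, or decay of the hydroperoxide during a slow reaction. The fallback reverses the order of oxygenation, C5 first and C3 later. The price is that H3α becomes a second abstractable hydrogen in the ene step of the fallback, so its regiochemistry is less tightly fixed than in step 12.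
- It sets out from 12. TsOH in hot toluene moves the ring alkene into the tetrasubstituted position to give methyl eudesma-4,11(13)-dien-12-oate F4.
- The Schenck ene reaction (O2, tetraphenylporphyrin, light) on this alkene, whose faces differ only by the C14 methyl group, should give methyl 5α-hydroperoxyeudesma-4(15),11(13)-dien-12-oate F5.
- TBSCl/imidazole masks the hydroperoxide as methyl 5α-(tert-butyldimethylsilylperoxy)eudesma-4(15),11(13)-dien-12-oate F6.
- Riley oxidation (SeO2 cat., t-BuOOH, CH2Cl2) hydroxylates C3, the only allylic C–H position of C4=C15. It removes the axial H3α and returns oxygen to the same face, giving the 3α-hydroxy silyl peroxide F7.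
- Angeloylation through anhydride 16, as in step 10, gives the 3α-angeloyloxy silyl peroxide F8. HF·pyridine frees the hydroperoxide, and the route is rejoined at 20.

Further compounds
F0 | step 3 | none | none
F1 | step 11 | methyl 4β-hydroxy-3-oxoeudesm-11(13)-en-12-oate | C=C(C(=O)OC)[C@@H]1CC[C@@]2(C)CCC(=O)[C@](C)(O)[C@@H]2C1
F2 | step 11 | methyl 3-oxoeudesma-4,11(13)-dien-12-oate | C=C(C(=O)OC)[C@@H]1CC[C@@]2(C)CCC(=O)C(C)=C2C1
F3 | step 11 | methyl 3β-hydroxyeudesma-4,11(13)-dien-12-oate | C=C(C(=O)OC)[C@@H]1CC[C@@]2(C)CC[C@H](O)C(C)=C2C1
F4 | step 12 | methyl eudesma-4,11(13)-dien-12-oate | C=C(C(=O)OC)[C@@H]1CC[C@@]2(C)CCCC(C)=C2C1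
F5 | step 12 | methyl 5α-hydroperoxyeudesma-4(15),11(13)-dien-12-oate | C=C(C(=O)OC)[C@@H]1CC[C@@]2(C)CCCC(=C)[C@]2(OO)C1
F6 | step 12 | methyl 5α-(tert-butyldimethylsilylperoxy)eudesma-4(15),11(13)-dien-12-oate | C=C(C(=O)OC)[C@@H]1CC[C@@]2(C)CCCC(=C)[C@]2(OO[Si](C)(C)C(C)(C)C)C1
F7 | step 12 | methyl 3α-hydroxy-5α-(tert-butyldimethylsilylperoxy)eudesma-4(15),11(13)-dien-12-oate | C=C(C(=O)OC)[C@@H]1CC[C@@]2(C)CC[C@@H](O)C(=C)[C@]2(OO[Si](C)(C)C(C)(C)C)C1
F8 | step 12 | methyl 3α-angeloyloxy-5α-(tert-butyldimethylsilylperoxy)eudesma-4(15),11(13)-dien-12-oate | C=C(C(=O)OC)[C@@H]1CC[C@@]2(C)CC[C@@H](OC(=O)/C(C)=C\C)C(=C)[C@]2(OO[Si](C)(C)C(C)(C)C)C1
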